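**Retrosynthetic overview**

1. Target 18 comes from the tris-MOM flavanone 17 by one acidic cleavage of all three MOM ethers.
2. 17 comes from the aryl bromide 14: ring C, the only ring built in the route, is closed last by forming C4–C4a from an aryllithium at C4a onto a side-chain Weinreb amide.
3. 14 comes from phenol 8 and (R)-hydroxy amide 13: the O1–C2 ether is made by Mitsunobu inversion, which sets C2 as (S).
4. 8 comes from 2-methylresorcinol 1 (ring A) and prenyl bromide 6; 13 comes from 4-hydroxyacetophenone 9 (ring B).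
5. Feature: ring A is fully substituted, and of the two carbons flanking the O1-bearing C8a, C8 carries the prenyl group; C4a is therefore the only site for a bromine and an aryl anion, and that anion can only close ring C by bonding to C4.

Key step: step 10

Remark: 4′-O is carried as a MOM ether, not a silyl ether; it survives the NaH-mediated Claisen condensation and allows a single acidic deprotection, so the base-sensitive flavanone never meets fluoride.

**Route**

Step 1
Reactants: 1 2-methylresorcinol
Product: 2 1,3-bis(methoxymethoxy)-2-methylbenzene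
Conditions: NaH (2.4 equiv), MOMCl (2.4 equiv), DMF, 0 °C → rt
Reagents that add atoms: chloromethyl methyl ether, COCCl
Why: O-alkylation of the bis-phenoxide with the reactive chloromethyl ether (MOM protection, Williamson type) should cap both hydroxyls.

Step 2
Reactants: 2 1,3-bis(methoxymethoxy)-2-methylbenzene
Product: 4 3,5-bis(methoxymethoxy)-4-methylphenol, via aryl pinacol boronate 3 (not isolated)
Conditions: HBpin (1.5 equiv), [Ir(OMe)(cod)]2 (1.5 mol %), 4,4′-di-tert-butyl-2,2′-bipyridine (3 mol %), THF, 60 °C; concentrate; then NaOH (aq), 30% H2O2, THF, 0 °C → rt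
Reagents that add atoms: pinacolborane, CC1(C)OBOC1(C)C (boryl group of 3); hydrogen peroxide, OO (phenol oxygen of 4)
Why: Sterically governed iridium-catalysed aromatic C–H borylation should take the one ring carbon without an ortho substituent (meta to both MOM ethers, para to the methyl), and basic peroxide oxidation of the boronate (aryl migration from boron to oxygen) then gives the phenol in the same flask.

Step 3
Reactants: 4 3,5-bis(methoxymethoxy)-4-methylphenol
Product: 5 2,6-dibromo-3,5-bis(methoxymethoxy)-4-methylphenol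
Conditions: NBS (2.0 equiv), MeCN, −20 → 0 °C
Reagents that add atoms: N-bromosuccinimide, O=C1CCC(=O)N1Br
Why: Electrophilic aromatic bromination of the activated phenol; the two positions ortho to the free hydroxyl are equivalent and are the only open ring carbons, so two equivalents should give one product under non-acidic conditions that spare the MOM ethers.

Step 4
Reactants: 5 2,6-dibromo-3,5-bis(methoxymethoxy)-4-methylphenol; 6 prenyl bromide (1-bromo-3-methylbut-2-ene)
Product: 8 2-bromo-3,5-bis(methoxymethoxy)-4-methyl-6-(3-methylbut-2-en-1-yl)phenol, via dilithio phenolate 7 (not isolated)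
Conditions: t-BuLi (3.1 equiv), THF, −78 °C; then CuBr·SMe2 (0.2 equiv), 6 (1.2 equiv), −78 → 0 °C; AcOH quench
Reagents that add atoms: none
Why: Deprotonation of the phenol followed by a single bromine–lithium exchange (a second exchange would have to build a trianion) and copper-catalysed SN2 allylation of the aryl–metal at the primary carbon of prenyl bromide should replace one of the two equivalent bromines by prenyl.

Step 5
Reactants: 9 4-hydroxyacetophenone
Product: 10 4-(methoxymethoxy)acetophenone
Conditions: NaH (1.1 equiv), MOMCl (1.1 equiv), DMF, 0 °C → rt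
Reagents that add atoms: chloromethyl methyl ether, COCCl
Why: The phenoxide forms in preference to the ketone enolate and is O-alkylated by the chloromethyl ether (MOM protection).

Step 6
Reactants: 10 4-(methoxymethoxy)acetophenone
Product: 11 ethyl 3-[4-(methoxymethoxy)phenyl]-3-oxopropanoate
Conditions: NaH (2.5 equiv), (EtO)2CO (3 equiv), THF, reflux; AcOH quench
Reagents that add atoms: diethyl carbonate, CCOC(=O)OCC
Why: Crossed Claisen condensation of the methyl ketone enolate with diethyl carbonate, driven forward by deprotonation of the beta-keto ester formed; the MOM ether is inert to the base.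

Step 7
Reactants: 11 ethyl 3-[4-(methoxymethoxy)phenyl]-3-oxopropanoate
Product: 12 ethyl (R)-3-hydroxy-3-[4-(methoxymethoxy)phenyl]propanoate
Conditions: RuCl[(R,R)-TsDPEN](p-cymene) (1 mol %), HCO2H/Et3N (5:2), EtOAc, 30 °C
Reagents that add atoms: none
Why: Noyori–Ikariya asymmetric transfer hydrogenation of an aryl ketone; the (R,R)-catalyst should deliver hydride to the face that gives the (R)-benzylic alcohol, as for simple aryl ketones, through the arene CH/π contact in the outer-sphere transition state.

Step 8
Reactants: 12 ethyl (R)-3-hydroxy-3-[4-(methoxymethoxy)phenyl]propanoate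
Product: 13 (R)-3-hydroxy-N-methoxy-3-[4-(methoxymethoxy)phenyl]-N-methylpropanamide
Conditions: MeNH(OMe)·HCl (2.5 equiv), i-PrMgCl (5.5 equiv), THF, −20 → 0 °C
Reagents that add atoms: N,O-dimethylhydroxylamine hydrochloride, CNOC.Cl
Why: Direct aminolysis of the ester by the magnesium amide made in the flask (Weinreb amide formation), with the hydroxyl carried as its magnesium alkoxide and the stereocentre untouched; enantiomeric purity can be raised here by crystallisation if needed.

Step 9
Reactants: 8 2-bromo-3,5-bis(methoxymethoxy)-4-methyl-6-(3-methylbut-2-en-1-yl)phenol; 13 (R)-3-hydroxy-N-methoxy-3-[4-(methoxymethoxy)phenyl]-N-methylpropanamide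
Product: 14 (S)-3-[2-bromo-3,5-bis(methoxymethoxy)-4-methyl-6-(3-methylbut-2-en-1-yl)phenoxy]-N-methoxy-3-[4-(methoxymethoxy)phenyl]-N-methylpropanamide
Conditions: PPh3 (1.5 equiv), DIAD (1.5 equiv), toluene, 0 °C → rt
Reagents that add atoms: none
Why: Mitsunobu etherification, in which the acidic ortho-bromophenol displaces the benzylic oxyphosphonium by SN2 with inversion, (R) to (S); the non-polar solvent and low temperature are chosen to hold back ionisation and elimination.

Step 10
Reactants: 14 (S)-3-[2-bromo-3,5-bis(methoxymethoxy)-4-methyl-6-(3-methylbut-2-en-1-yl)phenoxy]-N-methoxy-3-[4-(methoxymethoxy)phenyl]-N-methylpropanamide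
Product: 17 (2S)-5,7-bis(methoxymethoxy)-2-[4-(methoxymethoxy)phenyl]-6-methyl-8-(3-methylbut-2-en-1-yl)chroman-4-one, via C4a aryllithium 15 (not isolated), via chelated lithium hemiaminal alkoxide 16 (not isolated)
Conditions: t-BuLi (2.1 equiv), THF, −100 °C, then −78 °C; AcOH/THF quench at −78 °C
Reagents that add atoms: none
Why: Bromine–lithium exchange (the second equivalent of t-BuLi destroys the t-BuBr formed) gives the C4a aryllithium 15, held between the O1 and 5-O oxygens, which adds to the amide carbonyl to form C4–C4a; the N-methoxy chelate 16 persists until the acetic acid quench and only then collapses to the ketone with loss of N,O-dimethylhydroxylamine. The closest known reaction type is the Parham cyclisation (halogen–lithium exchange followed by intramolecular acylation), which is established for Weinreb amides and for chroman-4-ones. Ring C closes in a 6-exo-trig mode, the carbonyl oxygen staying outside the new ring. No stereocentre is formed in 17; C2 was set in step 9 and is not touched, because the ketone is released only in the buffered quench and never meets base, so retro-oxa-Michael opening cannot scramble it. The step needs chemoselectivity for exchange and closure over deprotonation at C3 (which would expel the aryloxide) and over addition of t-BuLi to the amide; the very fast exchange at −100 °C on a bromide flanked by two oxygens, the six-membered reach of the amide and the bulk of t-BuLi should secure it. Regiochemistry is not in question, since bromine marks C4a and every other ring A carbon is substituted.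

Step 11
Reactants: 17 (2S)-5,7-bis(methoxymethoxy)-2-[4-(methoxymethoxy)phenyl]-6-methyl-8-(3-methylbut-2-en-1-yl)chroman-4-one
Product: 18 6-methyl-8-prenylnaringenin, (2S)-5,7-dihydroxy-2-(4-hydroxyphenyl)-6-methyl-8-(3-methylbut-2-en-1-yl)chroman-4-one
Conditions: HCl (3 M aq.), MeOH, 40 °C
Reagents that add atoms: none
Why: Acid-catalysed acetal exchange with methanol should cleave all three MOM ethers (the 5-O ether assisted by the neighbouring carbonyl), under conditions mild enough to leave the prenyl alkene and the acid-stable C2 configuration alone.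

**Compound list**

1 | 2-methylresorcinol | Cc1c(O)cccc1O | starting material
2 | 1,3-bis(methoxymethoxy)-2-methylbenzene | COCOc1cccc(OCOC)c1C | intermediate
3 | 2-[3,5-bis(methoxymethoxy)-4-methylphenyl]-4,4,5,5-tetramethyl-1,3,2-dioxaborolane | COCOc1cc(B2OC(C)(C)C(C)(C)O2)cc(OCOC)c1C | intermediate
4 | 3,5-bis(methoxymethoxy)-4-methylphenol | COCOc1cc(O)cc(OCOC)c1C | intermediate
5 | 2,6-dibromo-3,5-bis(methoxymethoxy)-4-methylphenol | COCOc1c(Br)c(O)c(Br)c(OCOC)c1C | intermediate
6 | prenyl bromide (1-bromo-3-methylbut-2-ene) | CC(C)=CCBr | starting material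
7 | lithium 2-bromo-6-lithio-3,5-bis(methoxymethoxy)-4-methylphenolate | COCOc1c(Br)c(O[Li])c([Li])c(OCOC)c1C | intermediate
8 | 2-bromo-3,5-bis(methoxymethoxy)-4-methyl-6-(3-methylbut-2-en-1-yl)phenol | COCOc1c(Br)c(O)c(CC=C(C)C)c(OCOC)c1C | intermediate
9 | 4-hydroxyacetophenone | CC(=O)c1ccc(O)cc1 | starting material
10 | 4-(methoxymethoxy)acetophenone | CC(=O)c1ccc(OCOC)cc1 | intermediate
11 | ethyl 3-[4-(methoxymethoxy)phenyl]-3-oxopropanoate | CCOC(=O)CC(=O)c1ccc(OCOC)cc1 | intermediate
12 | ethyl (R)-3-hydroxy-3-[4-(methoxymethoxy)phenyl]propanoate | CCOC(=O)C[C@@H](O)c1ccc(OCOC)cc1 | intermediate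
13 | (R)-3-hydroxy-N-methoxy-3-[4-(methoxymethoxy)phenyl]-N-methylpropanamide | CON(C)C(=O)C[C@@H](O)c1ccc(OCOC)cc1 | intermediate
14 | (S)-3-[2-bromo-3,5-bis(methoxymethoxy)-4-methyl-6-(3-methylbut-2-en-1-yl)phenoxy]-N-methoxy-3-[4-(methoxymethoxy)phenyl]-N-methylpropanamide | CC(C)=CCc1c(OCOC)c(C)c(OCOC)c(Br)c1O[C@H](c1ccc(OCOC)cc1)CC(=O)N(C)OC | intermediate
15 | (S)-3-[2-lithio-3,5-bis(methoxymethoxy)-4-methyl-6-(3-methylbut-2-en-1-yl)phenoxy]-N-methoxy-3-[4-(methoxymethoxy)phenyl]-N-methylpropanamide | CC(C)=CCc1c(OCOC)c(C)c(OCOC)c([Li])c1O[C@H](c1ccc(OCOC)cc1)CC(=O)N(C)OC | intermediate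
16 | lithium (2S)-4-[methoxy(methyl)amino]-5,7-bis(methoxymethoxy)-2-[4-(methoxymethoxy)phenyl]-6-methyl-8-(3-methylbut-2-en-1-yl)chroman-4-olate (C4 not defined, transient) | CC(C)=CCc1c(OCOC)c(C)c(OCOC)c2c1O[C@H](c1ccc(OCOC)cc1)CC2(O[Li])N(C)OC | intermediate
17 | (2S)-5,7-bis(methoxymethoxy)-2-[4-(methoxymethoxy)phenyl]-6-methyl-8-(3-methylbut-2-en-1-yl)chroman-4-one | CC(C)=CCc1c(OCOC)c(C)c(OCOC)c2c1O[C@H](c1ccc(OCOC)cc1)CC2=O | intermediate
18 | 6-methyl-8-prenylnaringenin, (2S)-5,7-dihydroxy-2-(4-hydroxyphenyl)-6-methyl-8-(3-methylbut-2-en-1-yl)chroman-4-one | CC(C)=CCc1c(O)c(C)c(O)c2c1O[C@H](c1ccc(O)cc1)CC2=O | target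

**Step count**

Total: 11 steps. Longest linear sequence: 7 steps (steps 1–4 and 9–11; the ring B branch, steps 5–8 and 9–11, is equally long).

**Steps most likely to fail**

Step 10. The strong base may remove a C3 proton, after which the aryloxide is expelled by elimination; the aryllithium may be protonated before it closes; or t-BuLi may add to the amide. The fallback keeps an aryllithium closure but changes the acyl acceptor to a lithium carboxylate, which is not enolised under these conditions (the Parham cycliacylation of bromoaryl carboxylic acids is known). It sets out from 8 and 12 and comes back at 17. Mitsunobu coupling of 8 with hydroxy ester 12 (PPh3, DIAD, toluene, 0 °C) should give ethyl (S)-3-[2-bromo-3,5-bis(methoxymethoxy)-4-methyl-6-(3-methylbut-2-en-1-yl)phenoxy]-3-[4-(methoxymethoxy)phenyl]propanoate F1. Saponification with LiOH in THF/H2O at 0 °C should give (S)-3-[2-bromo-3,5-bis(methoxymethoxy)-4-methyl-6-(3-methylbut-2-en-1-yl)phenoxy]-3-[4-(methoxymethoxy)phenyl]propanoic acid F2. Deprotonation with n-BuLi (1 equiv, −78 °C) and exchange with t-BuLi (2.1 equiv, −100 °C) should give lithium (S)-3-[2-lithio-3,5-bis(methoxymethoxy)-4-methyl-6-(3-methylbut-2-en-1-yl)phenoxy]-3-[4-(methoxymethoxy)phenyl]propanoate F3. This should close to dilithium (2S)-5,7-bis(methoxymethoxy)-2-[4-(methoxymethoxy)phenyl]-6-methyl-8-(3-methylbut-2-en-1-yl)chromane-4,4-bis(olate) F4, and an acetic acid quench then returns 17.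

Step 9. The oxyphosphonium at the electron-rich benzylic carbon may ionise and erode the configuration; it may lose a C3 proton and give the cinnamamide; or the doubly ortho-substituted phenol may couple slowly. The fallback reverses the order of bond formation: C4–C4a is made first by intermolecular acylation and O1–C2 is closed afterwards by an intramolecular Mitsunobu reaction. It sets out from 13 and 8 and comes back at 17. Silylation of 13 (TBSCl, imidazole, DMF) should give (R)-3-(tert-butyldimethylsilyloxy)-N-methoxy-3-[4-(methoxymethoxy)phenyl]-N-methylpropanamide F5. Phenol 8 with t-BuLi (3.1 equiv, THF, −78 °C) should give lithium 2-lithio-3,5-bis(methoxymethoxy)-4-methyl-6-(3-methylbut-2-en-1-yl)phenolate F6. Addition of F5 to F6 and an acetic acid quench should give (R)-3-(tert-butyldimethylsilyloxy)-1-[2-hydroxy-4,6-bis(methoxymethoxy)-5-methyl-3-(3-methylbut-2-en-1-yl)phenyl]-3-[4-(methoxymethoxy)phenyl]propan-1-one F7. Desilylation with HF·pyridine in THF should give (R)-3-hydroxy-1-[2-hydroxy-4,6-bis(methoxymethoxy)-5-methyl-3-(3-methylbut-2-en-1-yl)phenyl]-3-[4-(methoxymethoxy)phenyl]propan-1-one F8. Ring closure of F8 with PPh3 and DIAD in toluene at 0 °C, with inversion at the carbinol carbon, should give 17.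

Step 4. The exchange may stop short or go on to the second bromine, and the phenoxide oxygen or the tertiary terminus of the allyl unit may be attacked instead of the primary carbon. The fallback brings in the prenyl group by a sigmatropic route without any organometallic step. It sets out from 4 and comes back at 8. Monobromination (NBS, 1.0 equiv, CH2Cl2, −78 °C) should give 2-bromo-3,5-bis(methoxymethoxy)-4-methylphenol F9. O-Alkylation with 2-methylbut-3-yn-2-yl trifluoroacetate (CuCl2 cat., DBU, MeCN, 0 °C) should give 2-bromo-3,5-bis(methoxymethoxy)-4-methyl-1-(2-methylbut-3-yn-2-yloxy)benzene F10. Semihydrogenation (H2, Pd/CaCO3 poisoned with Pb(OAc)2, quinoline, EtOAc) should give 2-bromo-3,5-bis(methoxymethoxy)-4-methyl-1-(2-methylbut-3-en-2-yloxy)benzene F11. Aromatic Claisen rearrangement of F11 (N,N-diethylaniline, 130 °C) to the only free ortho carbon should give 8.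

**Further compounds**

F1 | step 10 | ethyl (S)-3-[2-bromo-3,5-bis(methoxymethoxy)-4-methyl-6-(3-methylbut-2-en-1-yl)phenoxy]-3-[4-(methoxymethoxy)phenyl]propanoate | CC(C)=CCc1c(OCOC)c(C)c(OCOC)c(Br)c1O[C@H](c1ccc(OCOC)cc1)CC(=O)OCC
F2 | step 10 | (S)-3-[2-bromo-3,5-bis(methoxymethoxy)-4-methyl-6-(3-methylbut-2-en-1-yl)phenoxy]-3-[4-(methoxymethoxy)phenyl]propanoic acid | CC(C)=CCc1c(OCOC)c(C)c(OCOC)c(Br)c1O[C@H](c1ccc(OCOC)cc1)CC(=O)O
F3 | step 10 | lithium (S)-3-[2-lithio-3,5-bis(methoxymethoxy)-4-methyl-6-(3-methylbut-2-en-1-yl)phenoxy]-3-[4-(methoxymethoxy)phenyl]propanoate | CC(C)=CCc1c(OCOC)c(C)c(OCOC)c([Li])c1O[C@H](c1ccc(OCOC)cc1)CC(=O)O[Li]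
F4 | step 10 | dilithium (2S)-5,7-bis(methoxymethoxy)-2-[4-(methoxymethoxy)phenyl]-6-methyl-8-(3-methylbut-2-en-1-yl)chromane-4,4-bis(olate) | CC(C)=CCc1c(OCOC)c(C)c(OCOC)c2c1O[C@H](c1ccc(OCOC)cc1)CC2(O[Li])O[Li]
F5 | step 9 | (R)-3-(tert-butyldimethylsilyloxy)-N-methoxy-3-[4-(methoxymethoxy)phenyl]-N-methylpropanamide | CON(C)C(=O)C[C@@H](O[Si](C)(C)C(C)(C)C)c1ccc(OCOC)cc1
F6 | step 9 | lithium 2-lithio-3,5-bis(methoxymethoxy)-4-methyl-6-(3-methylbut-2-en-1-yl)phenolate | CC(C)=CCc1c(O[Li])c([Li])c(OCOC)c(C)c1OCOC
F7 | step 9 | (R)-3-(tert-butyldimethylsilyloxy)-1-[2-hydroxy-4,6-bis(methoxymethoxy)-5-methyl-3-(3-methylbut-2-en-1-yl)phenyl]-3-[4-(methoxymethoxy)phenyl]propan-1-one | CC(C)=CCc1c(O)c(C(=O)C[C@@H](O[Si](C)(C)C(C)(C)C)c2ccc(OCOC)cc2)c(OCOC)c(C)c1OCOC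
F8 | step 9 | (R)-3-hydroxy-1-[2-hydroxy-4,6-bis(methoxymethoxy)-5-methyl-3-(3-methylbut-2-en-1-yl)phenyl]-3-[4-(methoxymethoxy)phenyl]propan-1-one | CC(C)=CCc1c(O)c(C(=O)C[C@@H](O)c2ccc(OCOC)cc2)c(OCOC)c(C)c1OCOC
F9 | step 4 | 2-bromo-3,5-bis(methoxymethoxy)-4-methylphenol | COCOc1cc(O)c(Br)c(OCOC)c1C
F10 | step 4 | 2-bromo-3,5-bis(methoxymethoxy)-4-methyl-1-(2-methylbut-3-yn-2-yloxy)benzene | C#CC(C)(C)Oc1cc(OCOC)c(C)c(OCOC)c1Br
F11 | step 4 | 2-bromo-3,5-bis(methoxymethoxy)-4-methyl-1-(2-methylbut-3-en-2-yloxy)benzene | C=CC(C)(C)Oc1cc(OCOC)c(C)c(OCOC)c1Br
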